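Everything rests on cutting the three O–S bonds at O3 (ring C), O7 (ring A) and O4' (ring B), which leads back to intact kaempferol and a masked sulfuryl donor. In one operation three equivalents of 2,2,2-trichloroethyl chlorosulfate should sulfate these hydroxyls as neutral, chromatographable sulfate diesters. The step exploits the O5–H of ring A, which is tied into a six-membered hydrogen bond with the C4 carbonyl oxygen of ring C and lies peri to it, so that it is the least acidic and least accessible hydroxyl and stays free. The precursor is unprotected kaempferol with all four hydroxyls open. Reductive removal of the trichloroethyl groups and cation exchange then release the trisulfate.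

Key step: step 2

Assumption: the target SMILES is read as the free tris(hydrogen sulfate). Because aryl hydrogen sulfates tend to lose sulfate under their own acidity, the triammonium salt 8 is treated as the storage form and the free acid 9 is liberated last, cold, by cation exchange.

Step 1
Reactants: 1 2,2,2-trichloroethanol; 2 sulfuryl chloride
Product: 3 2,2,2-trichloroethyl chlorosulfate
Conditions: pyridine (1 equiv), Et2O, −78 °C → rt; alcohol–pyridine solution added to SO2Cl2; filter, wash, distil
Reagents that add atoms: none
Why: Chlorosulfonylation of an alcohol (nucleophilic substitution at the sulfur of SO2Cl2): inverse addition into cold SO2Cl2 keeps the reagent in excess so that only one chloride is displaced, and the electron-poor trichloroethyl group makes the chlorosulfate stable enough to wash and distil.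

Step 2
Reactants: 4 kaempferol; 3 2,2,2-trichloroethyl chlorosulfate (three equivalents are consumed, one per O–S bond)
Product: 7 kaempferol 3,7,4'-tris(2,2,2-trichloroethyl sulfate), via kaempferol 7-(2,2,2-trichloroethyl sulfate) 5 (not isolated), via kaempferol 7,4'-bis(2,2,2-trichloroethyl sulfate) 6 (not isolated)
Conditions: 3 (3.3 equiv, added dropwise), Et3N (3.6 equiv), DMAP (0.5 equiv), THF, 0 °C → rt; silica gel chromatography
Reagents that add atoms: 2,2,2-trichloroethyl chlorosulfate 3 (two further equivalents beside the one on the Reactants line), O=S(=O)(Cl)OCC(Cl)(Cl)Cl.O=S(=O)(Cl)OCC(Cl)(Cl)Cl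
Why: DMAP attacks the sulfur of 3 and displaces chloride to give an N-sulfonylpyridinium salt, which the triethylammonium phenoxides of 4 attack at sulfur with release of DMAP, so each of the three equivalents of 3 forms one aryl or enol O–S bond. The closest known reaction type is the DMAP-mediated O-sulfonylation of phenols with alkyl chlorosulfates, which gives trichloroethyl-masked aryl sulfates. No ring is closed and no stereocentre is created. The selectivity required is site selectivity among four hydroxyls: O7–H and O4'–H, both vinylogous acids through the C4 carbonyl, should react first, and the enolic O3–H, only weakly hydrogen-bonded in a five-membered arrangement, should follow. O5–H is held in the six-membered chelate to the C4 carbonyl oxygen and is flanked by the peri carbonyl, so with a small excess of 3 added slowly at 0 °C it should remain unsulfated. The neutral triester can be purified on silica, where the retained chelated O5–H resonance would be expected to confirm the substitution pattern before any charged species is made.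

Step 3
Reactants: 7 kaempferol 3,7,4'-tris(2,2,2-trichloroethyl sulfate)
Product: 8 triammonium kaempferol 3,7,4'-tri-O-sulfate
Conditions: Zn dust, HCO2NH4, MeOH, rt; filter through Celite; C18 (H2O–MeOH)
Reagents that add atoms: ammonium formate (three equivalents supply the three ammonium counter-ions), [NH4+].[O-]C=O.[NH4+].[O-]C=O.[NH4+].[O-]C=O
Why: Reductive β-elimination (reductive fragmentation of a 2,2,2-trichloroethyl ester): Zn transfers two electrons to a C–Cl bond of each CCl3 group and the resulting carbanion expels the aryl sulfate monoanion with 1,1-dichloroethene, while buffered neutral methanol at room temperature should leave the chromone carbonyl, the C2=C3 bond and the aryl S–O bonds untouched and HCO2NH4 supplies the ammonium counter-ions.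

Step 4
Reactants: 8 triammonium kaempferol 3,7,4'-tri-O-sulfate
Product: 9 kaempferol 3,7,4'-tri-O-sulfate (free acid, the target)
Conditions: Dowex 50W sulfonic acid resin (H+ form), H2O, 0–4 °C; eluate freeze-dried at once
Reagents that add atoms: none
Why: Cation exchange on a sulfonic acid resin: ammonium is retained while the strongly acidic aryl hydrogen sulfate groups pass through as the solvated acid, and low temperature, short contact and immediate freeze-drying should limit acid-catalysed S–O hydrolysis, to which the O3 sulfate is the most exposed.

Compound list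
1 | 2,2,2-trichloroethanol | OCC(Cl)(Cl)Cl | starting material
2 | sulfuryl chloride | O=S(=O)(Cl)Cl | starting material
3 | 2,2,2-trichloroethyl chlorosulfate | O=S(=O)(Cl)OCC(Cl)(Cl)Cl | intermediate
4 | kaempferol, 3,5,7-trihydroxy-2-(4-hydroxyphenyl)-4H-chromen-4-one | O=c1c(O)c(-c2ccc(O)cc2)oc2cc(O)cc(O)c12 | starting material
5 | kaempferol 7-(2,2,2-trichloroethyl sulfate), with the 3-, 5- and 4'-hydroxyls free | O=c1c(O)c(-c2ccc(O)cc2)oc2cc(OS(=O)(=O)OCC(Cl)(Cl)Cl)cc(O)c12 | intermediate (not isolated)
6 | kaempferol 7,4'-bis(2,2,2-trichloroethyl sulfate), with the 3- and 5-hydroxyls free | O=c1c(O)c(-c2ccc(OS(=O)(=O)OCC(Cl)(Cl)Cl)cc2)oc2cc(OS(=O)(=O)OCC(Cl)(Cl)Cl)cc(O)c12 | intermediate (not isolated)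
7 | kaempferol 3,7,4'-tris(2,2,2-trichloroethyl sulfate), with the 5-hydroxyl free | O=c1c(OS(=O)(=O)OCC(Cl)(Cl)Cl)c(-c2ccc(OS(=O)(=O)OCC(Cl)(Cl)Cl)cc2)oc2cc(OS(=O)(=O)OCC(Cl)(Cl)Cl)cc(O)c12 | intermediate
8 | triammonium kaempferol 3,7,4'-tri-O-sulfate | O=c1c(OS(=O)(=O)[O-])c(-c2ccc(OS(=O)(=O)[O-])cc2)oc2cc(OS(=O)(=O)[O-])cc(O)c12.[NH4+].[NH4+].[NH4+] | intermediate
9 | kaempferol 3,7,4'-tri-O-sulfate, achiral | O=c1c(OS(=O)(=O)O)c(-c2ccc(OS(=O)(=O)O)cc2)oc2cc(OS(=O)(=O)O)cc(O)c12 | target

Total step count: 4
Longest linear sequence: 4 steps (1 → 2 → 3 → 4 from 2,2,2-trichloroethanol and sulfuryl chloride); 3 steps counted from kaempferol.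

Steps most likely to fail

Step 2. The sulfation may lose its site selectivity: it may stall before the enolic O3–H has reacted, or run on to the chelated O5–H. The amine bases may also strip a sulfuryl group from the electron-poor ring A diester. In each case the diester mixture would be hard to separate. The fallback sets out from kaempferol 4 and abandons the masked diester for direct carbodiimide-driven sulfation. Bu4NHSO4 and dicyclohexylcarbodiimide in pyridine at 4 °C → rt are known to sulfate flavonol hydroxyls stepwise at O7, O4' and O3 and to leave the chelated O5–H alone. After filtration of the urea and gel filtration on Sephadex LH-20 this should give tris(tetrabutylammonium) kaempferol 3,7,4'-tri-O-sulfate F1. KOAc in methanol should then precipitate tripotassium kaempferol 3,7,4'-tri-O-sulfate F2. Passage of F2 through the sulfonic acid resin (H+ form) in cold water, as in step 4, brings the fallback back to the route at compound 9.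

Step 4. The S–O bonds, first of all that of the O3 sulfate, may be cleaved under acid catalysis while the strongly acidic eluate is concentrated, or the exchange of ammonium may remain incomplete. The fallback sets out from 8 and replaces the resin by a stoichiometric precipitation metathesis. Ba(OH)2 (1.5 equiv) in water, with the liberated ammonia stripped under reduced pressure at room temperature, should give barium kaempferol 3,7,4'-tri-O-sulfate F3 (three barium ions per two trianions). Titration at 0 °C with exactly 1.5 equiv of dilute H2SO4 and centrifugation of BaSO4 should leave a salt-free solution of the free acid of known titre. This can be used as such or freeze-dried from high dilution, and the fallback comes back to the route at compound 9.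

Step 3. The reductive fragmentation may stop short if zinc ions are bound at the O5–H/C4 carbonyl chelate site and the salts coat the metal, and sulfate may be lost while zinc salts are removed. The fallback sets out from kaempferol 4 and changes the mask to one removed by nucleophilic dealkylation, so that no metal reductant is used. 2-Methylpropan-1-ol and sulfuryl chloride 2 (pyridine, Et2O, −78 °C) should give 2-methylpropyl chlorosulfate F4. The trianion of 4, made with NaN(SiMe3)2 (3 equiv) in THF–DMPU at −78 °C and so confined to the three most acidic hydroxyls, should then react with three equivalents of F4 at −78 → 0 °C to give kaempferol 3,7,4'-tris(2-methylpropyl sulfate) F5. NaI in acetone at 55 °C should remove the isobutyl groups by SN2 attack at the primary carbon and precipitate trisodium kaempferol 3,7,4'-tri-O-sulfate F6. The sulfonic acid resin (H+ form) of step 4 then brings the fallback back to the route at compound 9.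

Further compounds
F1 | step 2 | tris(tetrabutylammonium) kaempferol 3,7,4'-tri-O-sulfate | O=c1c(OS(=O)(=O)[O-])c(-c2ccc(OS(=O)(=O)[O-])cc2)oc2cc(OS(=O)(=O)[O-])cc(O)c12.CCCC[N+](CCCC)(CCCC)CCCC.CCCC[N+](CCCC)(CCCC)CCCC.CCCC[N+](CCCC)(CCCC)CCCC
F2 | step 2 | tripotassium kaempferol 3,7,4'-tri-O-sulfate | O=c1c(OS(=O)(=O)[O-])c(-c2ccc(OS(=O)(=O)[O-])cc2)oc2cc(OS(=O)(=O)[O-])cc(O)c12.[K+].[K+].[K+]
F3 | step 4 | barium kaempferol 3,7,4'-tri-O-sulfate (3 Ba : 2 trianions) | O=c1c(OS(=O)(=O)[O-])c(-c2ccc(OS(=O)(=O)[O-])cc2)oc2cc(OS(=O)(=O)[O-])cc(O)c12.O=c1c(OS(=O)(=O)[O-])c(-c2ccc(OS(=O)(=O)[O-])cc2)oc2cc(OS(=O)(=O)[O-])cc(O)c12.[Ba+2].[Ba+2].[Ba+2]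
F4 | step 3 | 2-methylpropyl chlorosulfate (isobutyl chlorosulfate) | CC(C)COS(=O)(=O)Cl
F5 | step 3 | kaempferol 3,7,4'-tris(2-methylpropyl sulfate) | O=c1c(OS(=O)(=O)OCC(C)C)c(-c2ccc(OS(=O)(=O)OCC(C)C)cc2)oc2cc(OS(=O)(=O)OCC(C)C)cc(O)c12
F6 | step 3 | trisodium kaempferol 3,7,4'-tri-O-sulfate | O=c1c(OS(=O)(=O)[O-])c(-c2ccc(OS(=O)(=O)[O-])cc2)oc2cc(OS(=O)(=O)[O-])cc(O)c12.[Na+].[Na+].[Na+]
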